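**Retrosynthetic overview**
- Final step: both Ar–CH2 bonds (ring A C3–CH2OH and the phthalide C3a–CH2) are made at once by coupling a nucleophilic hydroxymethyl reagent (Bu3SnCH2OH, a formaldehyde anion equivalent) with the two aryl bromides of an unprotected triphenol dibromide. The ring B benzyl alcohol then closes onto its neighbouring methyl ester.
- The dibromide comes from a dialdehyde diaryl ether by double Pinnick oxidation/methylation and BBr3 dealkylation.
- The diaryl ether C–O bond is an SNAr of a fully substituted ring B phenol on a ring A 2-fluorobenzaldehyde.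
- Ring A comes from 2-bromo-1,3-difluoro-5-methylbenzene (the bromine first blocks C3, then serves as the coupling handle). Ring B comes from 2-hydroxy-3,4-dimethoxybenzaldehyde (its CHO becomes the aryl methyl).
- Ring order: both benzene rings are bought; the γ-lactone is the only ring formed, and it is formed last.

Assumption: the target has no stereocentre, so the SMILES defines one achiral compound and no stereocontrol is needed; 2-bromo-1,3-difluoro-5-methylbenzene is taken as a catalogue compound.

**Step 1**
Reactants: 1 2-bromo-1,3-difluoro-5-methylbenzene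
Product: 3 3-bromo-2,4-difluoro-6-methylbenzaldehyde, via aryllithium 2 (not isolated)
Conditions: LDA (1.1 equiv), THF, −78 °C; then DMF, −78 → −40 °C; aq. HCl
Reagents that add atoms: N,N-dimethylformamide CN(C)C=O
Why: Fluorine-directed ortho-lithiation followed by formylation; the two ring C–H positions are equivalent by symmetry and each lies ortho to a fluorine, and keeping the anion at −78 °C suppresses LiF loss and halogen migration.

**Step 2**
Reactants: 3 3-bromo-2,4-difluoro-6-methylbenzaldehyde
Product: 4 4-(benzyloxy)-3-bromo-2-fluoro-6-methylbenzaldehyde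
Conditions: BnOH (1.05 equiv), Cs2CO3, DMSO, 50 °C
Reagents that add atoms: benzyl alcohol OCc1ccccc1
Why: SNAr at the fluorine para to the formyl group, which is less hindered (Br/H neighbours) than the ortho fluorine (CHO/Br neighbours); the non-coordinating Cs+/DMSO medium gives no chelation-directed ortho delivery, and the first alkoxy group deactivates the ring against a second substitution.

**Step 3**
Reactants: 5 2-hydroxy-3,4-dimethoxybenzaldehyde
Product: 6 2,3-dimethoxy-6-methylphenol
Conditions: H2 (3 bar), 10% Pd/C, AcOH, rt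
Reagents that add atoms: none
Why: Catalytic hydrogenation/hydrogenolysis of an electron-rich salicylaldehyde to the o-cresol via the benzylic alcohol; this leaves the oxygen next to the new methyl group free and the other two as methyl ethers.

**Step 4**
Reactants: 6 2,3-dimethoxy-6-methylphenol
Product: 7 4-hydroxy-2,3-dimethoxy-5-methylbenzaldehyde
Conditions: Cl2CHOMe, TiCl4, CH2Cl2, −10 → 0 °C; then aq. HCl
Reagents that add atoms: dichloromethyl methyl ether COC(Cl)Cl; water O
Why: Rieche formylation; both positions ortho to the phenol are blocked, so the electrophile enters para to OH and ortho to OMe, the most activated free position.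

**Step 5**
Reactants: 7 4-hydroxy-2,3-dimethoxy-5-methylbenzaldehyde
Product: 8 2-bromo-4-hydroxy-5,6-dimethoxy-3-methylbenzaldehyde
Conditions: NBS (1.05 equiv), MeCN, 0 °C → rt
Reagents that add atoms: N-bromosuccinimide O=C1CCC(=O)N1Br
Why: Electrophilic aromatic bromination at the only remaining ring C–H, which is para to a methoxy group (the same pattern as the known 2-bromination of syringaldehyde).

**Step 6**
Reactants: 4 4-(benzyloxy)-3-bromo-2-fluoro-6-methylbenzaldehyde; 8 2-bromo-4-hydroxy-5,6-dimethoxy-3-methylbenzaldehyde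
Product: 9 4-(benzyloxy)-3-bromo-2-(3-bromo-4-formyl-5,6-dimethoxy-2-methylphenoxy)-6-methylbenzaldehyde
Conditions: Cs2CO3, DMSO, 110 °C, N2
Reagents that add atoms: none
Why: SNAr diaryl ether formation; the one remaining fluorine is ortho to the formyl group and is the only good leaving group, fluoride being far better than bromide so both C–Br bonds survive, and the addition–elimination path tolerates the four ortho substituents better than a metal-catalysed coupling would.

**Step 7**
Reactants: 9 4-(benzyloxy)-3-bromo-2-(3-bromo-4-formyl-5,6-dimethoxy-2-methylphenoxy)-6-methylbenzaldehyde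
Product: 11 methyl 4-(benzyloxy)-3-bromo-2-[3-bromo-5,6-dimethoxy-4-(methoxycarbonyl)-2-methylphenoxy]-6-methylbenzoate, via diacid 10 (not isolated)
Conditions: NaClO2, NaH2PO4, 2-methyl-2-butene, t-BuOH/THF/H2O, rt; then MeI, K2CO3, DMF, rt
Reagents that add atoms: sodium chlorite [O-]Cl=O.[Na+]; iodomethane CI
Why: Double Pinnick oxidation, which copes with hindered aryl aldehydes while the alkene scavenger protects the electron-rich rings from HOCl, followed by carboxylate O-methylation, an SN2 at MeI that is not slowed by the ortho substituents.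

**Step 8**
Reactants: 11 methyl 4-(benzyloxy)-3-bromo-2-[3-bromo-5,6-dimethoxy-4-(methoxycarbonyl)-2-methylphenoxy]-6-methylbenzoate
Product: 12 methyl 3-bromo-2-[3-bromo-5,6-dihydroxy-4-(methoxycarbonyl)-2-methylphenoxy]-4-hydroxy-6-methylbenzoate
Conditions: BBr3 (6 equiv), CH2Cl2, −78 → 0 °C; then H2O
Reagents that add atoms: none
Why: Lewis-acid ether cleavage; the benzyl ether, the methoxy group chelated to the ester and its catechol neighbour all cleave at or below 0 °C, where methyl esters, the diaryl ether and the aryl bromides are stable. All dealkylation is done before the acid-sensitive benzylic alcohol exists.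

**Step 9**
Reactants: 12 methyl 3-bromo-2-[3-bromo-5,6-dihydroxy-4-(methoxycarbonyl)-2-methylphenoxy]-4-hydroxy-6-methylbenzoate
Product: 14 methyl 2-[(6,7-dihydroxy-4-methyl-1-oxo-1,3-dihydro-2-benzofuran-5-yl)oxy]-4-hydroxy-3-(hydroxymethyl)-6-methylbenzoate (the target), via bis(hydroxymethyl) diester 13 (not isolated)
Conditions: Bu3SnCH2OH (3 equiv), Pd(P(t-Bu)3)2 (10 mol %), 1,4-dioxane, 100 °C, Ar
Reagents that add atoms: (tributylstannyl)methanol CCCC[Sn](CCCC)(CCCC)CO
Why: Twofold Migita–Kosugi–Stille coupling with a hydroxymethyl anion equivalent, so the formaldehyde carbon is delivered as a nucleophile to two electrophilic aryl bromide carbons; the neutral medium tolerates the free phenols and avoids base-induced depsidone or dioxin closure, the ring B o-(hydroxymethyl)benzoate lactonises with loss of methanol while the ring A alcohol (meta to its ester) stays open, and no stereocentre is created.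

**Compound list**
1 | 2-bromo-1,3-difluoro-5-methylbenzene | Cc1cc(F)c(Br)c(F)c1 | starting material
2 | (3-bromo-2,4-difluoro-6-methylphenyl)lithium | [Li]c1c(C)cc(F)c(Br)c1F | intermediate
3 | 3-bromo-2,4-difluoro-6-methylbenzaldehyde | O=Cc1c(C)cc(F)c(Br)c1F | intermediate
4 | 4-(benzyloxy)-3-bromo-2-fluoro-6-methylbenzaldehyde | O=Cc1c(C)cc(OCc2ccccc2)c(Br)c1F | intermediate
5 | 2-hydroxy-3,4-dimethoxybenzaldehyde | O=Cc1ccc(OC)c(OC)c1O | starting material
6 | 2,3-dimethoxy-6-methylphenol | Cc1ccc(OC)c(OC)c1O | intermediate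
7 | 4-hydroxy-2,3-dimethoxy-5-methylbenzaldehyde | O=Cc1cc(C)c(O)c(OC)c1OC | intermediate
8 | 2-bromo-4-hydroxy-5,6-dimethoxy-3-methylbenzaldehyde | O=Cc1c(Br)c(C)c(O)c(OC)c1OC | intermediate
9 | 4-(benzyloxy)-3-bromo-2-(3-bromo-4-formyl-5,6-dimethoxy-2-methylphenoxy)-6-methylbenzaldehyde | O=Cc1c(C)cc(OCc2ccccc2)c(Br)c1Oc1c(C)c(Br)c(C=O)c(OC)c1OC | intermediate
10 | 4-(benzyloxy)-3-bromo-2-(3-bromo-4-carboxy-5,6-dimethoxy-2-methylphenoxy)-6-methylbenzoic acid | OC(=O)c1c(C)cc(OCc2ccccc2)c(Br)c1Oc1c(C)c(Br)c(C(=O)O)c(OC)c1OC | intermediate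
11 | methyl 4-(benzyloxy)-3-bromo-2-[3-bromo-5,6-dimethoxy-4-(methoxycarbonyl)-2-methylphenoxy]-6-methylbenzoate | COC(=O)c1c(C)cc(OCc2ccccc2)c(Br)c1Oc1c(C)c(Br)c(C(=O)OC)c(OC)c1OC | intermediate
12 | methyl 3-bromo-2-[3-bromo-5,6-dihydroxy-4-(methoxycarbonyl)-2-methylphenoxy]-4-hydroxy-6-methylbenzoate | COC(=O)c1c(C)cc(O)c(Br)c1Oc1c(C)c(Br)c(C(=O)OC)c(O)c1O | intermediate
13 | methyl 2-[5,6-dihydroxy-3-(hydroxymethyl)-4-(methoxycarbonyl)-2-methylphenoxy]-4-hydroxy-3-(hydroxymethyl)-6-methylbenzoate | COC(=O)c1c(C)cc(O)c(CO)c1Oc1c(C)c(CO)c(C(=O)OC)c(O)c1O | intermediate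
14 | methyl 2-[(6,7-dihydroxy-4-methyl-1-oxo-1,3-dihydro-2-benzofuran-5-yl)oxy]-4-hydroxy-3-(hydroxymethyl)-6-methylbenzoate (NP-007516) | COC(=O)c1c(C)cc(O)c(CO)c1Oc1c(C)c2c(c(O)c1O)C(=O)OC2 | target

**Step count and risks**
Total step count: 9. Longest linear sequence: 7 steps (5 → 6 → 7 → 8 → 9 → 11 → 12 → 14; the ring A branch 1 → 3 → 4 joins at step 6).

Steps most likely to fail:

Step 9. The free catechol may inhibit palladium, oxidative addition at the ring A bromide (flanked by OH and OAr) is slow, and butyl transfer or hydrodebromination can compete. The fallback sets out from 12 and masks the three phenols with Ac2O/pyridine/DMAP as methyl 4-acetoxy-3-bromo-2-[5,6-diacetoxy-3-bromo-4-(methoxycarbonyl)-2-methylphenoxy]-6-methylbenzoate F1. The same hydroxymethyl-anion Stille coupling (Bu3SnCH2OH, Pd(PPh3)4, dioxane, 100 °C) is then run on this phenol-free substrate and gives the lactonised methyl 4-acetoxy-2-[(6,7-diacetoxy-4-methyl-1-oxo-1,3-dihydro-2-benzofuran-5-yl)oxy]-3-(hydroxymethyl)-6-methylbenzoate F2. Catalytic K2CO3 in MeOH at 0 °C removes the aryl acetates (an acetyl that has migrated to the benzylic oxygen is removed as well), and the route is rejoined at 14.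

Step 6. The phenoxide of 8 is a vinylogous carboxylate and is flanked by CH3 and OMe, and the fluoride of 4 is flanked by CHO and Br and is deactivated by the para benzyloxy group, so the substitution may stall. The fallback sets out from 8 and takes the electron-withdrawing formyl group out of conjugation. HC(OMe)3/MeOH with catalytic TsOH gives 3-bromo-4-(dimethoxymethyl)-5,6-dimethoxy-2-methylphenol F3. Its far more nucleophilic phenoxide is coupled with 4 (Cs2CO3, DMSO, 90 °C) to 4-(benzyloxy)-3-bromo-2-[3-bromo-4-(dimethoxymethyl)-5,6-dimethoxy-2-methylphenoxy]-6-methylbenzaldehyde F4. Dilute HCl/THF in the work-up hydrolyses the acetal, and the route is rejoined at 9.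

Step 2. An aldehyde can steer alkoxides to the ortho fluorine, so a mixture of regioisomers is possible. The fallback sets out from 3 and swaps the activating group for a nitrile, which cannot chelate and gives dependable para substitution. NH2OH·HCl/HCO2Na in HCO2H at 100 °C gives 3-bromo-2,4-difluoro-6-methylbenzonitrile F5. BnOH/t-BuOK in THF at 0 °C gives 4-(benzyloxy)-3-bromo-2-fluoro-6-methylbenzonitrile F6. DIBAL-H in toluene at −78 °C followed by aqueous HCl hydrolysis of the imine rejoins the route at 4.

**Further compounds**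
F1 | step 9 | methyl 4-acetoxy-3-bromo-2-[5,6-diacetoxy-3-bromo-4-(methoxycarbonyl)-2-methylphenoxy]-6-methylbenzoate | COC(=O)c1c(C)cc(OC(C)=O)c(Br)c1Oc1c(C)c(Br)c(C(=O)OC)c(OC(C)=O)c1OC(C)=O
F2 | step 9 | methyl 4-acetoxy-2-[(6,7-diacetoxy-4-methyl-1-oxo-1,3-dihydro-2-benzofuran-5-yl)oxy]-3-(hydroxymethyl)-6-methylbenzoate | COC(=O)c1c(C)cc(OC(C)=O)c(CO)c1Oc1c(C)c2c(c(OC(C)=O)c1OC(C)=O)C(=O)OC2
F3 | step 6 | 3-bromo-4-(dimethoxymethyl)-5,6-dimethoxy-2-methylphenol | COC(OC)c1c(Br)c(C)c(O)c(OC)c1OC
F4 | step 6 | 4-(benzyloxy)-3-bromo-2-[3-bromo-4-(dimethoxymethyl)-5,6-dimethoxy-2-methylphenoxy]-6-methylbenzaldehyde | O=Cc1c(C)cc(OCc2ccccc2)c(Br)c1Oc1c(C)c(Br)c(C(OC)OC)c(OC)c1OC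
F5 | step 2 | 3-bromo-2,4-difluoro-6-methylbenzonitrile | N#Cc1c(C)cc(F)c(Br)c1F
F6 | step 2 | 4-(benzyloxy)-3-bromo-2-fluoro-6-methylbenzonitrile | N#Cc1c(C)cc(OCc2ccccc2)c(Br)c1F
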